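The earlier runs and the new flask are simulated with made-up constants, noise included.

One product uses up one starting material and one coupling partner, so each charge loses the same concentration to product.

| flask | starting material | coupling partner | capture agent | remark | time |
|---|---|---|---|---|---|
| Saturday's | 9 mM | 21 mM | 2 mM | run made earlier |  |
| Tuesday's | 27 mM | 21 mM | 2 mM | run made earlier |  |
| Thursday's | 20 mM | 8.9 mM | 2 mM | run made earlier |  |
| larch | 20 mM | 21.0 mM | 2.00 mM |  | 8.0 min |
| alder | 6.0 mM | 5.00 mM | 2.00 mM |  | 8.0 min |

| run | time / min | product / % | starting material / % |
|---|---|---|---|
| Saturday's | 1.50 | 31 | 41 |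
| Saturday's | 3.00 | 53 | 30 |
| Saturday's | 5.00 | 68 | 20 |
| Saturday's | 6.00 | 74 | 14 |
| Saturday's | 8.00 | 77 | 11 |
| Tuesday's | 0.667 | 13 | 63 |
| Tuesday's | 1.33 | 28 | 55 |
| Tuesday's | 2.50 | 38 | 48 |
| Tuesday's | 4.00 | 46 | 44 |
| Tuesday's | 8.00 | 60 | 36 |
| Thursday's | 0.667 | 7 | 78 |
| Thursday's | 1.33 | 15 | 75 |
| Thursday's | 2.50 | 20 | 70 |
| Thursday's | 4.00 | 26 | 66 |
| Thursday's | 8.00 | 36 | 61 |

(each reading ± 2 percentage points)

- the analysis behind the earlier runs scatters by 2 percentage points, standard deviation

* which one finishes higher in amount of product, in percent of the starting material charged ("neither" within 2 percentage points) (larch / alder / neither)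
* amount of product at the end, in percent of the starting material charged, larch
* amount of product at the end, in percent of the starting material charged, alder

The last row of each table, at 8.00 min, can be read with that balance. Take each charge less its product, as a fraction of that charge, and divide the richer fraction by the poorer. The gap between the charges, divided by the natural log of that ratio, gives a concentration. Saturday's row gives 11.2 mM. Tuesday's row gives 10.7 mM, and Thursday's 9.18 mM. The rows lie close together, although their charges differ widely.

Their mean, 10.4 mM, is the half-way charge: the equal charge of both partners of which this plain second-order reckoning turns half into product by that time. For near-equal charges, the product is the mean charge times mean/(mean + half-way charge).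

My own reckoning follows. Larch has a mean charge of 20.5 mM, about twice the half-way charge, which gives 68.1 %. Alder has 5.50 mM, about half of it, which gives 31.8 %.

The forecast says larch, with larch at 67 % (60 % to 73 %) and alder at 34 % (26 % to 44 %): “Alder runs dilute, so the bimolecular rate is low”. Its alder figure stands higher than mine.

The flasks give larch 67.3 % and alder 38.2 %, so larch finishes higher.

    starting material + coupling partner ⇌ open intermediate (K = 43.0 M⁻¹, k = 7.70 M⁻¹ s⁻¹)
    open intermediate ⇌ product + released group (K = 0.0340 M, k = 0.0130 s⁻¹)
    coupling partner → decomposed reagent (k = 0.00140 s⁻¹)
    open intermediate + capture agent → trapped intermediate (k = 0.430 M⁻¹ s⁻¹)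
    released group → by-product carried off (k = 0.270 s⁻¹)

Larch, at twice the half-way charge, ends above half; alder, at half of it, ends below. Alder's short finish is mainly due to its low charge of coupling partner, its limiting reagent: with larch's charge of partner, alder reaches 82.9 %. The neighbour of alder charged with 20 mM of coupling partner has charges 14.0 mM apart, too far for the near-equal rule, so the log reading is run backwards. With the half-way charge it gives that neighbour 80.3 % of product, and that flask gives 81.9 %.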